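You are asked two questions: what [product] stands at the end of each of the flasks below, and what course that row takes.

| setting | south-east | north-west | south | teal | red | blue | amber | ochre |
|---|---|---|---|---|---|---|---|---|
| substrate | 8.9 mM | 42 mM | 130 mM | 10 mM | 20 mM | 40 mM | 80 mM | 150 mM |
| coupling partner | 24 mM | 24 mM | 24 mM | 24.0 mM | 24.0 mM | 24.0 mM | 24.0 mM | 24.0 mM |
| remark | run made earlier | run made earlier | run made earlier |  |  |  |  |  |
| time |  |  |  | 5.0 min | 5.0 min | 5.0 min | 5.0 min | 5.0 min |

- south-east (time / min: product / %): 0.417: 14; 1.33: 38; 2.50: 51; 4.00: 56
- north-west (time / min: product / %): 0.250: 3; 0.667: 2; 1.50: 7; 4.00: 9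
- south (time / min: product / %): 0.833: 0; 2.00: 2; 2.50: 1; 4.00: 1

(standard deviation of a reading: 1.5 percentage points)

- on the list of suspects stand: intermediate B <-> intermediate C; substrate + coupling partner -> intermediate B; coupling partner + intermediate A -> product; substrate + coupling partner <-> intermediate A
- "hardly changes" means that all values lie within two and a half points (for a concentration: within two and a half percent of the largest)

* [product] at the end for teal, red, blue, amber, ochre, in this order
* the course of these numbers from the first flask to the last (falls all the way / hardly changes / rises all the way / falls, then rises / rises, then falls)

Teal's neighbour is the south-east run, which looks nearly the same, so start there. The suspect steps let substrate reach product by taking up coupling partner twice. I therefore define the ceiling as the smaller of one and the partner charge over twice the substrate charge. The fill is the product fraction over that ceiling, and south-east's last reading, at 4.00 min, gives 0.560. In both flasks substrate is the limiting reagent, because the partner charge over twice the substrate charge stands above one, so the ceiling is one in each and I let teal inherit that fill as an estimate. The small thing I correct for is teal's extra time, 1.00 min, and I leave the difference in substrate charge uncorrected. South-east's rise over its last interval is 5 percentage points and slowing, so I take half of that slope, a correction of 0.0167. Teal's fill then comes to 0.577, or 5.77 mM.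

At higher substrate charges, with coupling partner held at its charge, the ceiling falls. North-west reads a fill of 0.315 and south reads 0.108, though the scatter on south's fill is 0.162. Interpolating between them gives amber 0.226, or 2.71 mM. If red kept south-east's fill, it would hold 6.72 mM, so I expect the row to rise, then fall.

The forecast, reasoning “so more substrate gives less product”, gave 5.4 mM, 6 mM, 4 mM, 2.2 mM and 1.2 mM, rises, then falls, which is below my figures for teal and amber.

The flasks give 5.80 mM, 6.67 mM, 5.14 mM, 3.31 mM and 2.02 mM, rises, then falls.

    intermediate B ⇌ intermediate C (K = 3.90, k = 0.0290 s⁻¹)
    substrate + coupling partner → intermediate B (k = 0.600 L mol⁻¹ s⁻¹)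
    coupling partner + intermediate A → product (k = 0.930 L mol⁻¹ s⁻¹)
    substrate + coupling partner ⇌ intermediate A (K = 120 L mol⁻¹, k = 3.70 L mol⁻¹ s⁻¹)

Teal's fill is 0.580, south-east's 0.560 plus the correction, and amber's is 0.276 against the interpolated 0.226. At 0.0865 min in teal, the forward step to intermediate A alone uses coupling partner 8.7 times as fast as the step to product does, and intermediate A is made 7.06 times faster than it is used up, each step taken net. At 5.00 min in teal, that ratio of making to using up is 0.135, and intermediate A stands at 3.76% of the substrate charged.

All runs were generated by integration with constants of no real substance; noise was put on by code.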